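**Strategy.** The cyclohexane ring (C5–C10, elemane numbering) is disconnected at C6–C7, where the C6 carbinol sits beside the C7 2-carboxyallyl unit (C11=C13, C12): the signature of a γ-selective 2-(alkoxycarbonyl)allyl-metal addition to an aldehyde. An intramolecular zinc Barbier allylation therefore closes the ring, installs the acrylate in its final position and oxidation state, and sets C6 and C7 in one operation. Its precursor is an acyclic C6 aldehyde whose C5 and C10 centres come from a reagent-controlled Ireland–Claisen rearrangement and whose C8 centre comes from (R)-glycidol; C7 carries a (Z)-2-(bromomethyl)enoate made by Baylis–Hillman reaction and SN2′ bromination. Acylation at C8 and fluoride unmasking finish the synthesis.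

Key step: step 17

**Remarks on the chemistry**
- Numbering: ring C5–C6–C7–C8–C9–C10; C10 bears C14 (methyl) and the C1=C2 vinyl group; C5 bears C4(=C3)–C15; C7 bears C11(=C13)–C12.
- The configuration is taken exactly as the SMILES is written: 5R,6S,7S,8S,10R, i.e. the C5 branch, C6–O and the C7 acrylate mutually cis, C8–O trans to them, and the C10 vinyl group cis to the C5 branch.
- Assumption: the (S,S)-enantiomer of the bromoborane controller is taken to give the 5R,10R series from the enolate used in step 8; if the opposite sense were found, the antipode would be used with no other change.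
- Enolate pairing: the (E)-allylic ester must be paired with the boron enolate that has O–B cis to the C4 branch; the other enolate geometry would give the C10 epimer.
- Protecting groups (TES = triethylsilyl, TBS = tert-butyldimethylsilyl, TBDPS = tert-butyldiphenylsilyl, PMB = 4-methoxybenzyl, TMSE = 2-(trimethylsilyl)ethyl): C8 travels as TES ether, C15 as TBDPS ether and C6 as PMB ether until the aldehyde is needed, so each unmasking has one possible site. After ring closure C6–O is capped as TBS ether, which fluoride removes more slowly than the TMSE ester, so C6–O is freed only when C12 is already a carboxylate.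

**Route**

Step 1
Reactants: 1 (R)-glycidol
Product: 2 (2S)-pent-4-yne-1,2-diol
Conditions: lithium acetylide–ethylenediamine complex (2.5 equiv), DMSO, 10 °C → rt (slow addition of 1); aq. NH4Cl
Reagents that add atoms: lithium acetylide–ethylenediamine complex, [Li+].[C-]#C.NCCN
Why: The acetylide opens the epoxide of the glycidol alkoxide at the unsubstituted carbon (SN2 epoxide opening), so the glycidol stereocentre becomes C8 (S) without being touched.

Step 2
Reactants: 2 (2S)-pent-4-yne-1,2-diol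
Product: 3 (4S)-4,5-bis(triethylsilyloxy)pent-1-yne
Conditions: Et3SiCl (2.4 equiv), imidazole, DMF, 0 °C → rt
Reagents that add atoms: chlorotriethylsilane, CC[Si](Cl)(CC)CC
Why: Imidazole-promoted silyl ether formation covers both hydroxyls, and the primary and secondary TES ethers can be told apart later (step 11).

Step 3
Reactants: 3 (4S)-4,5-bis(triethylsilyloxy)pent-1-yne
Product: 5 (2E,5S)-3-methyl-5,6-bis(triethylsilyloxy)hex-2-en-1-ol, via alkenyl(dimethyl)alane 4 (not isolated)
Conditions: Me3Al, Cp2ZrCl2 (cat.), CH2Cl2, 0 °C → rt; then n-BuLi, THF, −78 °C; (CH2O)n, −78 °C → rt; aq. KNaC4H4O6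
Reagents that add atoms: trimethylaluminium, C[Al](C)C; paraformaldehyde (formaldehyde unit), C=O
Why: Zirconium-catalysed Negishi carboalumination adds methyl and aluminium syn across the terminal alkyne with methyl on C10, and the derived alanate traps formaldehyde with retention, which fixes the (E)-geometry of the allylic alcohol.

Step 4
Reactants: 6 monomethyl itaconate
Product: 7 methyl 3-(hydroxymethyl)but-3-enoate
Conditions: BH3·SMe2 (1.0 equiv), THF, −10 °C → rt; MeOH, then H2O
Reagents that add atoms: none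
Why: Borane reduces the free carboxylic acid through its acyloxyborane much faster than the methyl ester, and one equivalent leaves no B–H for hydroboration (chemoselective borane reduction of an acid).

Step 5
Reactants: 7 methyl 3-(hydroxymethyl)but-3-enoate
Product: 8 methyl 3-[(tert-butyldiphenylsilyloxy)methyl]but-3-enoate
Conditions: t-BuPh2SiCl, imidazole, CH2Cl2, 0 °C → rt (crude 7 used at once)
Reagents that add atoms: tert-butyl(chloro)diphenylsilane, CC(C)(C)[Si](Cl)(c1ccccc1)c1ccccc1
Why: Silyl ether formation at the primary allylic hydroxyl, done immediately, keeps the γ-hydroxy ester from lactonising and gives the most robust of the silyl groups at C15.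

Step 6
Reactants: 8 methyl 3-[(tert-butyldiphenylsilyloxy)methyl]but-3-enoate
Product: 9 3-[(tert-butyldiphenylsilyloxy)methyl]but-3-enoic acid
Conditions: LiOH·H2O, THF/H2O, 0 °C; then 1 M HCl to pH 4, 0 °C
Reagents that add atoms: lithium hydroxide, [Li+].[OH-]
Why: Saponification of the unhindered methyl ester at 0 °C is faster than α-deprotonation, so the β,γ-double bond should not move into conjugation, and the TBDPS ether is stable to LiOH.

Step 7
Reactants: 5 (2E,5S)-3-methyl-5,6-bis(triethylsilyloxy)hex-2-en-1-ol and 9 3-[(tert-butyldiphenylsilyloxy)methyl]but-3-enoic acid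
Product: 10 (2E,5S)-3-methyl-5,6-bis(triethylsilyloxy)hex-2-en-1-yl 3-[(tert-butyldiphenylsilyloxy)methyl]but-3-enoate
Conditions: DCC, DMAP (cat.), CH2Cl2, 0 °C
Reagents that add atoms: none
Why: Carbodiimide coupling (Steglich esterification) with only catalytic DMAP at 0 °C joins the two fragments without isomerising the β,γ-unsaturated acyl unit.

Step 8
Reactants: 10 (2E,5S)-3-methyl-5,6-bis(triethylsilyloxy)hex-2-en-1-yl 3-[(tert-butyldiphenylsilyloxy)methyl]but-3-enoate
Product: 13 (2R,3R)-2-[3-(tert-butyldiphenylsilyloxy)prop-1-en-2-yl]-3-[(2S)-2,3-bis(triethylsilyloxy)propyl]-3-methylpent-4-enoic acid, via boron ketene acetal 11 (not isolated), via acyloxyborane 12 (not isolated)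
Conditions: (4S,5S)-2-bromo-1,3-bis{[3,5-bis(trifluoromethyl)phenyl]sulfonyl}-4,5-diphenyl-1,3,2-diazaborolidine (1.5 equiv), i-Pr2NEt, CH2Cl2, −78 °C, then −20 → 4 °C; aq. work-up
Reagents that add atoms: none
Why: Soft enolisation by the chiral bromoborane and the hindered amine in CH2Cl2 should give ketene acetal 11 with O–B cis to the C4 branch, and its Ireland–Claisen rearrangement through a chair (C14 methyl axial and C9 chain equatorial on C10, C4 branch equatorial on C5) fixes the C5/C10 relative configuration, while the C2-symmetric sulfonamide ligand selects the enolate face and so the absolute configuration (5R,10R).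

Step 9
Reactants: 13 (2R,3R)-2-[3-(tert-butyldiphenylsilyloxy)prop-1-en-2-yl]-3-[(2S)-2,3-bis(triethylsilyloxy)propyl]-3-methylpent-4-enoic acid
Product: 14 (2R,3R)-2-[3-(tert-butyldiphenylsilyloxy)prop-1-en-2-yl]-3-[(2S)-2,3-bis(triethylsilyloxy)propyl]-3-methylpent-4-en-1-ol
Conditions: LiAlH4, Et2O, 0 °C → rt; aq. KNaC4H4O6
Reagents that add atoms: none
Why: Hydride reduction of the carboxylic acid to the primary alcohol (LiAlH4 reduction) leaves the silyl ethers and the alkenes untouched and does not affect C5.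

Step 10
Reactants: 14 (2R,3R)-2-[3-(tert-butyldiphenylsilyloxy)prop-1-en-2-yl]-3-[(2S)-2,3-bis(triethylsilyloxy)propyl]-3-methylpent-4-en-1-ol
Product: 15 4-methoxybenzyl ether of 14 at C6–O
Conditions: NaH, 4-methoxybenzyl chloride, Bu4NI (cat.), THF/DMF, 0 °C → rt
Reagents that add atoms: 4-methoxybenzyl chloride, COc1ccc(CCl)cc1
Why: Williamson etherification of the only free hydroxyl, all other oxygen functions being silyl ethers that are stable to NaH.

Step 11
Reactants: 15 4-methoxybenzyl ether of 14 at C6–O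
Product: 16 (2S,4R,5R)-4-ethenyl-6-[(4-methoxybenzyl)oxy]-4-methyl-5-[3-(tert-butyldiphenylsilyloxy)prop-1-en-2-yl]-2-(triethylsilyloxy)hexanal
Conditions: (COCl)2, DMSO, CH2Cl2, −78 → −35 °C; i-Pr2NEt, −78 → 0 °C
Reagents that add atoms: none
Why: Under Swern conditions a primary TES ether is cleaved by the chlorosulfonium reagent and oxidised in the same flask whereas the secondary TES, TBDPS and PMB ethers are not touched (oxidative desilylation–Swern oxidation), and the cold work-up with a hindered base avoids epimerisation at C8.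

Step 12
Reactants: 17 2-(trimethylsilyl)ethanol
Product: 18 2-(trimethylsilyl)ethyl acrylate
Conditions: acryloyl chloride, Et3N, CH2Cl2, 0 °C
Reagents that add atoms: acryloyl chloride, C=CC(=O)Cl
Why: O-Acylation of the primary alcohol by the acid chloride with an amine base is a routine ester formation.

Step 13
Reactants: 16 (2S,4R,5R)-4-ethenyl-6-[(4-methoxybenzyl)oxy]-4-methyl-5-[3-(tert-butyldiphenylsilyloxy)prop-1-en-2-yl]-2-(triethylsilyloxy)hexanal and 18 2-(trimethylsilyl)ethyl acrylate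
Product: 19 2-(trimethylsilyl)ethyl (4S,6R,7R)-6-ethenyl-3-hydroxy-8-[(4-methoxybenzyl)oxy]-6-methyl-2-methylidene-7-[3-(tert-butyldiphenylsilyloxy)prop-1-en-2-yl]-4-(triethylsilyloxy)octanoate (both epimers at the carbinol carbon C7)
Conditions: DABCO (1 equiv), 18 (5 equiv), neat, rt
Reagents that add atoms: none
Why: In the Baylis–Hillman reaction DABCO adds to the acrylate and the resulting enolate attacks the activated α-silyloxy aldehyde, the new C7 carbinol centre being formed without control, which does not matter because C7 becomes sp2 in step 14.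

Step 14
Reactants: 19 Baylis–Hillman adduct
Product: 20 2-(trimethylsilyl)ethyl (2Z,4S,6R,7R)-2-(bromomethyl)-6-ethenyl-8-[(4-methoxybenzyl)oxy]-6-methyl-7-[3-(tert-butyldiphenylsilyloxy)prop-1-en-2-yl]-4-(triethylsilyloxy)oct-2-enoate
Conditions: NBS, Me2S, CH2Cl2, 0 °C → rt
Reagents that add atoms: N-bromosuccinimide, O=C1CCC(=O)N1Br
Why: The bromosulfonium reagent activates the C7 hydroxyl and bromide attacks C13 with allylic transposition (SN2′ bromination), which should give the thermodynamically preferred geometry with C8 cis to CH2Br, i.e. the (Z)-bromide.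

Step 15
Reactants: 20 (Z)-allylic bromide
Product: 21 2-(trimethylsilyl)ethyl (2Z,4S,6R,7R)-2-(bromomethyl)-6-ethenyl-8-hydroxy-6-methyl-7-[3-(tert-butyldiphenylsilyloxy)prop-1-en-2-yl]-4-(triethylsilyloxy)oct-2-enoate
Conditions: DDQ, CH2Cl2/pH 7 phosphate buffer, 0 °C
Reagents that add atoms: none
Why: DDQ oxidises the electron-rich benzyl ether to an oxocarbenium ion that water hydrolyses (oxidative PMB cleavage), while the silyl ethers, the allylic bromide and the enoate are inert.

Step 16
Reactants: 21 C6 alcohol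
Product: 22 2-(trimethylsilyl)ethyl (2Z,4S,6R,7R)-2-(bromomethyl)-6-ethenyl-6-methyl-8-oxo-7-[3-(tert-butyldiphenylsilyloxy)prop-1-en-2-yl]-4-(triethylsilyloxy)oct-2-enoate
Conditions: Dess–Martin periodinane, NaHCO3, CH2Cl2, 0 °C; crude aldehyde used at once
Reagents that add atoms: none
Why: Dess–Martin oxidation under bicarbonate buffering forms the aldehyde without base, so the α-branched β,γ-unsaturated aldehyde (the acyclic precursor of the key step) should neither epimerise at C5 nor conjugate, and the allylic bromide is untouched.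

Step 17
Reactants: 22 acyclic C6 aldehyde with the (Z)-2-(bromomethyl)enoate at C7
Product: 24 2-(trimethylsilyl)ethyl (5R,6S,7S,8S,10R)-15-(tert-butyldiphenylsilyloxy)-6-hydroxy-8-(triethylsilyloxy)elema-1,3,11(13)-trien-12-oate, via allylzinc bromide 23 (not isolated)
Conditions: Zn dust (activated), THF/sat. aq. NH4Cl, high dilution, 0 °C → rt
Reagents that add atoms: none
Why: Zinc inserts into the activated allylic C13–Br bond and the 2-(alkoxycarbonyl)allylzinc 23 adds through its γ-carbon C7 to the C6 aldehyde in a closed six-membered Zimmerman–Traxler-type transition state, so that the double bond moves to C11=C13; the closest known reaction type is the zinc- or chromium-mediated intramolecular allylation of aldehydes by 2-(bromomethyl)acrylates used for α-methylene lactone annulation. The cyclohexane ring (C5–C10) closes in the 6-exo-trig mode. C7 is controlled by the chair of the forming ring, in which the C5 branch, the C8 silyloxy group and the C10 methyl group are equatorial (vinyl axial) and the C11 unit takes the pseudo-equatorial position trans to C8–O, an arrangement that also puts C8–H and not C9 in the alkene plane next to C13 and so avoids allylic 1,3-strain. C6 is controlled by the (Z)-geometry of the allyl unit (C8 cis to C13): in the cis-fused chair–chair transition state C8 is axial and C5 equatorial on the zinc-containing ring, which places the zinc-bound oxygen axial on the carbocycle and hence cis to both the C7 acrylate and the C5 branch. The step needs γ- rather than α-attack (six- versus eight-membered ring), addition faster than loss of the C8 oxygen by elimination, and no lactonisation; the short tether, the aqueous NH4Cl medium that protonates the zinc alkoxide at once, and the TMSE ester secure these.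

Step 18
Reactants: 24 cyclised hydroxy ester
Product: 25 2-(trimethylsilyl)ethyl (5R,6S,7R,8S,10R)-6-(tert-butyldimethylsilyloxy)-15-(tert-butyldiphenylsilyloxy)-8-(triethylsilyloxy)elema-1,3,11(13)-trien-12-oate (same spatial arrangement as 24; only the C7 descriptor changes)
Conditions: t-BuMe2SiOTf, 2,6-lutidine, CH2Cl2, −78 → 0 °C
Reagents that add atoms: tert-butyldimethylsilyl trifluoromethanesulfonate, CC(C)(C)[Si](C)(C)OS(=O)(=O)C(F)(F)F
Why: Silylation with the silyl triflate is fast enough for the hindered axial C6 hydroxyl and closes the lactonisation pathway to C12.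

Step 19
Reactants: 25 fully silylated ester
Product: 26 2-(trimethylsilyl)ethyl (5R,6S,7R,8S,10R)-6-(tert-butyldimethylsilyloxy)-15-(tert-butyldiphenylsilyloxy)-8-hydroxyelema-1,3,11(13)-trien-12-oate
Conditions: PPTS (cat.), MeOH/CH2Cl2, 0 °C → rt
Reagents that add atoms: none
Why: Acid-catalysed methanolysis removes the secondary TES ether far faster than the hindered TBS and the TBDPS ethers (selective desilylation), and with C6–O silylated no lactone can form.

Step 20
Reactants: 27 3-methylfuran-2(5H)-one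
Product: 29 (2Z)-4-acetoxy-2-methylbut-2-enoic acid, via sodium (2Z)-4-hydroxy-2-methylbut-2-enoate 28 (not isolated)
Conditions: NaOH (1.0 equiv), H2O/MeOH, 0 °C → rt, evaporate; Ac2O, pyridine, DMAP (cat.), 0 °C → rt; aq. NaHCO3, then cold 1 M HCl to pH 3
Reagents that add atoms: sodium hydroxide, [Na+].[OH-]; acetic anhydride, CC(=O)OC(C)=O
Why: Hydroxide opens the butenolide (saponification), the ring imposing the (Z)-geometry on 28, and acetylation of the primary hydroxyl while the carboxyl stays as its sodium salt (so that it cannot relactonise) gives the acid on acidification.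

Step 21
Reactants: 26 C8 alcohol and 29 (2Z)-4-acetoxy-2-methylbut-2-enoic acid
Product: 31 2-(trimethylsilyl)ethyl (5R,6S,7R,8S,10R)-8-[(2Z)-4-acetoxy-2-methylbut-2-enoyloxy]-6-(tert-butyldimethylsilyloxy)-15-(tert-butyldiphenylsilyloxy)elema-1,3,11(13)-trien-12-oate, via Yamaguchi mixed anhydride 30 (not isolated)
Conditions: 2,4,6-trichlorobenzoyl chloride, Et3N, toluene, rt; then 26, DMAP, toluene, rt
Reagents that add atoms: none
Why: Yamaguchi esterification through mixed anhydride 30 acylates the equatorial C8 hydroxyl, and the (Z)-geometry fixed by the butenolide is expected to survive when the DMAP loading and the temperature are kept low.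

Step 22
Reactants: 31 protected ester
Product: 32 (5R,6S,7S,8S,10R)-8-[(2Z)-4-acetoxy-2-methylbut-2-enoyloxy]-6,15-dihydroxyelema-1,3,11(13)-trien-12-oic acid
Conditions: (Me2N)3S+ Me3SiF2− (TASF), DMF, 0 °C → rt; pH 5 phosphate buffer, 0 °C
Reagents that add atoms: none
Why: Fluoride cleaves the primary TBDPS ether and the TMSE ester (β-elimination to ethene) before the hindered secondary TBS ether, so C6–O is freed only beside a carboxylate and cannot lactonise, and the non-basic fluoride source spares the acetate and the (Z)-enoate (fluoride desilylation).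

**Compound list**

1 | (R)-glycidol | C1[C@H](O1)CO | starting material
2 | (2S)-pent-4-yne-1,2-diol | C#CC[C@H](O)CO | intermediate
3 | (4S)-4,5-bis(triethylsilyloxy)pent-1-yne | C#CC[C@H](O[Si](CC)(CC)CC)CO[Si](CC)(CC)CC | intermediate
4 | dimethyl[(1E,4S)-2-methyl-4,5-bis(triethylsilyloxy)pent-1-en-1-yl]alane | C[Al](C)/C=C(\C)C[C@H](O[Si](CC)(CC)CC)CO[Si](CC)(CC)CC | intermediate
5 | (2E,5S)-3-methyl-5,6-bis(triethylsilyloxy)hex-2-en-1-ol | OC/C=C(\C)C[C@H](O[Si](CC)(CC)CC)CO[Si](CC)(CC)CC | intermediate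
6 | monomethyl itaconate (4-methoxy-2-methylidene-4-oxobutanoic acid) | C=C(CC(=O)OC)C(=O)O | starting material
7 | methyl 3-(hydroxymethyl)but-3-enoate | C=C(CO)CC(=O)OC | intermediate
8 | methyl 3-[(tert-butyldiphenylsilyloxy)methyl]but-3-enoate | C=C(CO[Si](c1ccccc1)(c1ccccc1)C(C)(C)C)CC(=O)OC | intermediate
9 | 3-[(tert-butyldiphenylsilyloxy)methyl]but-3-enoic acid | C=C(CO[Si](c1ccccc1)(c1ccccc1)C(C)(C)C)CC(=O)O | intermediate
10 | (2E,5S)-3-methyl-5,6-bis(triethylsilyloxy)hex-2-en-1-yl 3-[(tert-butyldiphenylsilyloxy)methyl]but-3-enoate | C=C(CO[Si](c1ccccc1)(c1ccccc1)C(C)(C)C)CC(=O)OC/C=C(\C)C[C@H](O[Si](CC)(CC)CC)CO[Si](CC)(CC)CC | intermediate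
11 | boron ketene acetal of 10 with the (4S,5S)-1,3-bis{[3,5-bis(trifluoromethyl)phenyl]sulfonyl}-4,5-diphenyl-1,3,2-diazaborolidin-2-yl group on oxygen, O–B cis to the C4 branch | C=C(CO[Si](c1ccccc1)(c1ccccc1)C(C)(C)C)/C=C(\OB1N(S(=O)(=O)c2cc(cc(c2)C(F)(F)F)C(F)(F)F)[C@@H](c2ccccc2)[C@H](c2ccccc2)N1S(=O)(=O)c1cc(cc(c1)C(F)(F)F)C(F)(F)F)OC/C=C(\C)C[C@H](O[Si](CC)(CC)CC)CO[Si](CC)(CC)CC | intermediate
12 | acyloxyborane: (4S,5S)-diazaborolidin-2-yl ester of acid 13 | C=C[C@@]([C@@H](C(=O)OB1N(S(=O)(=O)c2cc(cc(c2)C(F)(F)F)C(F)(F)F)[C@@H](c2ccccc2)[C@H](c2ccccc2)N1S(=O)(=O)c1cc(cc(c1)C(F)(F)F)C(F)(F)F)C(=C)CO[Si](c1ccccc1)(c1ccccc1)C(C)(C)C)(C)C[C@H](O[Si](CC)(CC)CC)CO[Si](CC)(CC)CC | intermediate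
13 | (2R,3R)-2-[3-(tert-butyldiphenylsilyloxy)prop-1-en-2-yl]-3-[(2S)-2,3-bis(triethylsilyloxy)propyl]-3-methylpent-4-enoic acid (5R,8S,10R in target numbering) | C=C[C@@]([C@@H](C(=O)O)C(=C)CO[Si](c1ccccc1)(c1ccccc1)C(C)(C)C)(C)C[C@H](O[Si](CC)(CC)CC)CO[Si](CC)(CC)CC | intermediate
14 | (2R,3R)-2-[3-(tert-butyldiphenylsilyloxy)prop-1-en-2-yl]-3-[(2S)-2,3-bis(triethylsilyloxy)propyl]-3-methylpent-4-en-1-ol | C=C[C@@]([C@@H](CO)C(=C)CO[Si](c1ccccc1)(c1ccccc1)C(C)(C)C)(C)C[C@H](O[Si](CC)(CC)CC)CO[Si](CC)(CC)CC | intermediate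
15 | 4-methoxybenzyl ether of 14 at C6–O (configuration as 14) | C=C[C@@]([C@@H](COCc1ccc(OC)cc1)C(=C)CO[Si](c1ccccc1)(c1ccccc1)C(C)(C)C)(C)C[C@H](O[Si](CC)(CC)CC)CO[Si](CC)(CC)CC | intermediate
16 | (2S,4R,5R)-4-ethenyl-6-[(4-methoxybenzyl)oxy]-4-methyl-5-[3-(tert-butyldiphenylsilyloxy)prop-1-en-2-yl]-2-(triethylsilyloxy)hexanal | C=C[C@@]([C@@H](COCc1ccc(OC)cc1)C(=C)CO[Si](c1ccccc1)(c1ccccc1)C(C)(C)C)(C)C[C@H](O[Si](CC)(CC)CC)C=O | intermediate
17 | 2-(trimethylsilyl)ethanol | C[Si](C)(C)CCO | starting material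
18 | 2-(trimethylsilyl)ethyl acrylate | C=CC(=O)OCC[Si](C)(C)C | intermediate
19 | 2-(trimethylsilyl)ethyl (4S,6R,7R)-6-ethenyl-3-hydroxy-8-[(4-methoxybenzyl)oxy]-6-methyl-2-methylidene-7-[3-(tert-butyldiphenylsilyloxy)prop-1-en-2-yl]-4-(triethylsilyloxy)octanoate, both epimers at the carbinol carbon | C=C[C@@]([C@@H](COCc1ccc(OC)cc1)C(=C)CO[Si](c1ccccc1)(c1ccccc1)C(C)(C)C)(C)C[C@H](O[Si](CC)(CC)CC)C(O)C(=C)C(=O)OCC[Si](C)(C)C | intermediate
20 | 2-(trimethylsilyl)ethyl (2Z,4S,6R,7R)-2-(bromomethyl)-6-ethenyl-8-[(4-methoxybenzyl)oxy]-6-methyl-7-[3-(tert-butyldiphenylsilyloxy)prop-1-en-2-yl]-4-(triethylsilyloxy)oct-2-enoate | C=C[C@@]([C@@H](COCc1ccc(OC)cc1)C(=C)CO[Si](c1ccccc1)(c1ccccc1)C(C)(C)C)(C)C[C@H](O[Si](CC)(CC)CC)/C=C(\CBr)C(=O)OCC[Si](C)(C)C | intermediate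
21 | 2-(trimethylsilyl)ethyl (2Z,4S,6R,7R)-2-(bromomethyl)-6-ethenyl-8-hydroxy-6-methyl-7-[3-(tert-butyldiphenylsilyloxy)prop-1-en-2-yl]-4-(triethylsilyloxy)oct-2-enoate | C=C[C@@]([C@@H](CO)C(=C)CO[Si](c1ccccc1)(c1ccccc1)C(C)(C)C)(C)C[C@H](O[Si](CC)(CC)CC)/C=C(\CBr)C(=O)OCC[Si](C)(C)C | intermediate
22 | 2-(trimethylsilyl)ethyl (2Z,4S,6R,7R)-2-(bromomethyl)-6-ethenyl-6-methyl-8-oxo-7-[3-(tert-butyldiphenylsilyloxy)prop-1-en-2-yl]-4-(triethylsilyloxy)oct-2-enoate (key-step precursor) | C=C[C@@]([C@@H](C=O)C(=C)CO[Si](c1ccccc1)(c1ccccc1)C(C)(C)C)(C)C[C@H](O[Si](CC)(CC)CC)/C=C(\CBr)C(=O)OCC[Si](C)(C)C | intermediate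
23 | allylzinc bromide of 22 (C13–ZnBr in place of C13–Br) | C=C[C@@]([C@@H](C=O)C(=C)CO[Si](c1ccccc1)(c1ccccc1)C(C)(C)C)(C)C[C@H](O[Si](CC)(CC)CC)/C=C(\C[Zn]Br)C(=O)OCC[Si](C)(C)C | intermediate
24 | 2-(trimethylsilyl)ethyl (5R,6S,7S,8S,10R)-15-(tert-butyldiphenylsilyloxy)-6-hydroxy-8-(triethylsilyloxy)elema-1,3,11(13)-trien-12-oate (key-step product) | C=C[C@@]1(C)C[C@H](O[Si](CC)(CC)CC)[C@@H](C(=C)C(=O)OCC[Si](C)(C)C)[C@@H](O)[C@H]1C(=C)CO[Si](c1ccccc1)(c1ccccc1)C(C)(C)C | intermediate
25 | 2-(trimethylsilyl)ethyl (5R,6S,7R,8S,10R)-6-(tert-butyldimethylsilyloxy)-15-(tert-butyldiphenylsilyloxy)-8-(triethylsilyloxy)elema-1,3,11(13)-trien-12-oate | C=C[C@@]1(C)C[C@H](O[Si](CC)(CC)CC)[C@@H](C(=C)C(=O)OCC[Si](C)(C)C)[C@@H](O[Si](C)(C)C(C)(C)C)[C@H]1C(=C)CO[Si](c1ccccc1)(c1ccccc1)C(C)(C)C | intermediate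
26 | 2-(trimethylsilyl)ethyl (5R,6S,7R,8S,10R)-6-(tert-butyldimethylsilyloxy)-15-(tert-butyldiphenylsilyloxy)-8-hydroxyelema-1,3,11(13)-trien-12-oate | C=C[C@@]1(C)C[C@H](O)[C@@H](C(=C)C(=O)OCC[Si](C)(C)C)[C@@H](O[Si](C)(C)C(C)(C)C)[C@H]1C(=C)CO[Si](c1ccccc1)(c1ccccc1)C(C)(C)C | intermediate
27 | 3-methylfuran-2(5H)-one | CC1=CCOC1=O | starting material
28 | sodium (2Z)-4-hydroxy-2-methylbut-2-enoate | [Na+].[O-]C(=O)/C(C)=C\CO | intermediate
29 | (2Z)-4-acetoxy-2-methylbut-2-enoic acid | OC(=O)/C(C)=C\COC(C)=O | intermediate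
30 | (2Z)-4-acetoxy-2-methylbut-2-enoic 2,4,6-trichlorobenzoic anhydride | O=C(OC(=O)c1c(Cl)cc(Cl)cc1Cl)/C(C)=C\COC(C)=O | intermediate
31 | 2-(trimethylsilyl)ethyl (5R,6S,7R,8S,10R)-8-[(2Z)-4-acetoxy-2-methylbut-2-enoyloxy]-6-(tert-butyldimethylsilyloxy)-15-(tert-butyldiphenylsilyloxy)elema-1,3,11(13)-trien-12-oate | C=C[C@@]1(C)C[C@H](OC(=O)/C(C)=C\COC(C)=O)[C@@H](C(=C)C(=O)OCC[Si](C)(C)C)[C@@H](O[Si](C)(C)C(C)(C)C)[C@H]1C(=C)CO[Si](c1ccccc1)(c1ccccc1)C(C)(C)C | intermediate
32 | (5R,6S,7S,8S,10R)-8-[(2Z)-4-acetoxy-2-methylbut-2-enoyloxy]-6,15-dihydroxyelema-1,3,11(13)-trien-12-oic acid | C=C[C@@]1(C)C[C@H](OC(=O)/C(C)=C\COC(C)=O)[C@@H](C(=C)C(=O)O)[C@@H](O)[C@H]1C(=C)CO | target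

**Totals**

Total step count: 22. Longest linear sequence: 17 steps (steps 1–3, 7–11, 13–19, 21, 22).

**Steps most likely to fail**

1. Step 17 (ring closure). The allylzinc may be protonated, or may lose the C8 silyloxy group by elimination through its C7-metallated isomer, before it reaches the hindered aldehyde; the aldehyde may epimerise at C5; or the zinc alkoxide may lactonise. Fallback, a preformed allylboron reagent in place of the in situ organozinc, setting out from 19: acetylation (Ac2O, DMAP, pyridine) would give the allylic acetate F1. Palladium-catalysed allylic borylation with bis(pinacolato)diboron (Pd2(dba)3 as the zerovalent palladium source, DMSO, 50 °C) would give, with allylic transposition, the 2-(borylmethyl)enoate F2 with C8 cis to CH2B. DDQ would free the C6 hydroxyl to give the boronate alcohol F3, and Dess–Martin oxidation would give the boronate aldehyde F4. F4 should cyclise at rt or on gentle warming (catalytic Sc(OTf)3 if needed) by intramolecular allylboration through the same closed chair arrangement to the cyclic borate F5 (not isolated). Mild aqueous work-up returns the route at 24.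

2. Step 8 (Ireland–Claisen). The β,γ-unsaturated ester may enolise with poor geometric control, which erodes the C5/C10 relative configuration, or the controller may select the enolate face poorly against the remote C8 centre. Fallback, the reversed olefin/enolate pairing, setting out from 3: deprotonation (n-BuLi, THF, −78 °C) and methyl chloroformate would give the ynoate F6. Syn addition of Me2CuLi (THF, −78 °C, cold quench) would give the (Z)-enoate F7, and i-Bu2AlH would reduce it to the (Z)-allylic alcohol F8. Coupling with 9 (DCC, cat. DMAP) would give the (Z)-allyl ester F9. Enolisation with the antipodal (4R,5R)-bromoborane and Et3N in toluene/hexane at −78 °C, conditions under which simple esters give the enolate with O–B trans to the α-substituent, would give the boron ketene acetal F10. Its chair rearrangement (C9 axial, methyl equatorial, C4 branch axial) leads to the same C5/C10 configuration through the acyloxyborane F11, and work-up returns the route at 13.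

3. Step 21 (acylation of C8–OH). The activated (Z)-enoate may isomerise to the (E)-isomer under nucleophilic catalysis, or acylation of the flanked C8 hydroxyl may be too slow. Fallback, building the (Z)-alkene on the ester, setting out from 26: acylation with 2-[bis(2,2,2-trifluoroethoxy)phosphoryl]propanoic acid (DCC, cat. DMAP, CH2Cl2) would give the phosphonopropanoate F12 (both epimers at the phosphonate carbon). Still–Gennari olefination (KN(SiMe3)2, 18-crown-6, THF, −78 °C) with 2-oxoethyl acetate would form the (Z)-trisubstituted enoate directly and return the route at 31.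

**Further compounds**

F1 | step 17 | C7 acetate of 19 (both C7 epimers) | C=C[C@@]([C@@H](COCc1ccc(OC)cc1)C(=C)CO[Si](c1ccccc1)(c1ccccc1)C(C)(C)C)(C)C[C@H](O[Si](CC)(CC)CC)C(OC(C)=O)C(=C)C(=O)OCC[Si](C)(C)C
F2 | step 17 | 2-(trimethylsilyl)ethyl 2-[(pinacolatoboryl)methyl]oct-2-enoate analogue of 20 (C13–Bpin in place of C13–Br, C8 cis to CH2B) | C=C[C@@]([C@@H](COCc1ccc(OC)cc1)C(=C)CO[Si](c1ccccc1)(c1ccccc1)C(C)(C)C)(C)C[C@H](O[Si](CC)(CC)CC)/C=C(\CB1OC(C)(C)C(C)(C)O1)C(=O)OCC[Si](C)(C)C
F3 | step 17 | boronate analogue of 21 (C6–OH free) | C=C[C@@]([C@@H](CO)C(=C)CO[Si](c1ccccc1)(c1ccccc1)C(C)(C)C)(C)C[C@H](O[Si](CC)(CC)CC)/C=C(\CB1OC(C)(C)C(C)(C)O1)C(=O)OCC[Si](C)(C)C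
F4 | step 17 | boronate analogue of 22 (C6 aldehyde) | C=C[C@@]([C@@H](C=O)C(=C)CO[Si](c1ccccc1)(c1ccccc1)C(C)(C)C)(C)C[C@H](O[Si](CC)(CC)CC)/C=C(\CB1OC(C)(C)C(C)(C)O1)C(=O)OCC[Si](C)(C)C
F5 | step 17 | C6–O–B(pinacolato) borate of 24 | C=C[C@@]1(C)C[C@H](O[Si](CC)(CC)CC)[C@@H](C(=C)C(=O)OCC[Si](C)(C)C)[C@@H](OB2OC(C)(C)C(C)(C)O2)[C@H]1C(=C)CO[Si](c1ccccc1)(c1ccccc1)C(C)(C)C
F6 | step 8 | methyl (5S)-5,6-bis(triethylsilyloxy)hex-2-ynoate | COC(=O)C#CC[C@H](O[Si](CC)(CC)CC)CO[Si](CC)(CC)CC
F7 | step 8 | methyl (2Z,5S)-3-methyl-5,6-bis(triethylsilyloxy)hex-2-enoate | COC(=O)/C=C(/C)C[C@H](O[Si](CC)(CC)CC)CO[Si](CC)(CC)CC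
F8 | step 8 | (2Z,5S)-3-methyl-5,6-bis(triethylsilyloxy)hex-2-en-1-ol | OC/C=C(/C)C[C@H](O[Si](CC)(CC)CC)CO[Si](CC)(CC)CC
F9 | step 8 | (2Z,5S)-3-methyl-5,6-bis(triethylsilyloxy)hex-2-en-1-yl 3-[(tert-butyldiphenylsilyloxy)methyl]but-3-enoate | C=C(CO[Si](c1ccccc1)(c1ccccc1)C(C)(C)C)CC(=O)OC/C=C(/C)C[C@H](O[Si](CC)(CC)CC)CO[Si](CC)(CC)CC
F10 | step 8 | boron ketene acetal of F9 with the (4R,5R)-diazaborolidin-2-yl group on oxygen, O–B trans to the C4 branch | C=C(CO[Si](c1ccccc1)(c1ccccc1)C(C)(C)C)/C=C(/OB1N(S(=O)(=O)c2cc(cc(c2)C(F)(F)F)C(F)(F)F)[C@H](c2ccccc2)[C@@H](c2ccccc2)N1S(=O)(=O)c1cc(cc(c1)C(F)(F)F)C(F)(F)F)OC/C=C(/C)C[C@H](O[Si](CC)(CC)CC)CO[Si](CC)(CC)CC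
F11 | step 8 | acyloxyborane: (4R,5R)-diazaborolidin-2-yl ester of acid 13 | C=C[C@@]([C@@H](C(=O)OB1N(S(=O)(=O)c2cc(cc(c2)C(F)(F)F)C(F)(F)F)[C@H](c2ccccc2)[C@@H](c2ccccc2)N1S(=O)(=O)c1cc(cc(c1)C(F)(F)F)C(F)(F)F)C(=C)CO[Si](c1ccccc1)(c1ccccc1)C(C)(C)C)(C)C[C@H](O[Si](CC)(CC)CC)CO[Si](CC)(CC)CC
F12 | step 21 | C8 2-[bis(2,2,2-trifluoroethoxy)phosphoryl]propanoate of 26 (both epimers at the phosphonate carbon) | C=C[C@@]1(C)C[C@H](OC(=O)C(C)P(=O)(OCC(F)(F)F)OCC(F)(F)F)[C@@H](C(=C)C(=O)OCC[Si](C)(C)C)[C@@H](O[Si](C)(C)C(C)(C)C)[C@H]1C(=C)CO[Si](c1ccccc1)(c1ccccc1)C(C)(C)C
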